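## Structural features

The target is a daucane sesquiterpenoid ester: a cyclopentane (C1–C5) fused through the C1–C5 bond to a cycloheptenone (C1, C5, C6, C7, C8, C9, C10), where C1 is the methyl-bearing fusion carbon, C5 the fusion CH, C4 the isopropyl carbinol and C8(Me)=C9–C10(=O) the enone. The fusion is trans (C1 methyl anti to H5), and C4, C5, C1 and C6 form an unbroken run of four stereocentres (1S,4R,5S,6S), with the C4 hydroxyl on the side of the C1 methyl and the C6 oxygen on the side of H5. C1 is quaternary and lies next to the C10 carbonyl, and C4 is a fully substituted carbinol. The fragile points are the enone with its γ-CH2 (C7) and δ-acyloxy group (C6), which a base can turn into a dienone by vinylogous β-elimination, the ester itself, and, in every intermediate that still carries the diene, the tertiary, doubly allylic C4–O bond, which ionises readily with acid. The real difficulty is the trans-fused five–seven system with the quaternary C1 and the C4/C5/C1 triad, followed by the oxygen at C6 on a flexible ring. The key step uses the fact that C9–C10(=O)–C1 is a three-carbon unit at the oxidation level of an oxyallyl cation, C5–C6–C7–C8 a four-carbon diene unit, and C2–C3–C4 a tether between them, so both rings close at once and the C6=C7 alkene that remains sits exactly where the C6 oxygen and the C8=C9 unsaturation have to be introduced. Bicyclic compounds are named below on the daucane skeleton (bicyclo[5.3.0]decane with methyl groups on C1 and C8 and a propan-2-yl group on C4) in this numbering.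

## Logic of the disconnections

**26 ⇒ 25 ⇒ 23 + 24.** The Si–O bond at C4 and the acyl C–O bond at C6 are cut. The ester is placed late because the δ-acyloxy enone is base-sensitive once formed, and the silyl group is kept to the end so that only one hydroxyl is free at the acylation. This removes the aromatic ester and leaves a hydroxy enone. The forward steps must acylate a hindered secondary alcohol without elimination and remove the silyl group without base.

**23 ⇒ 22 ⇒ 21 ⇒ 19 ⇒ 18.** No C–C bond is cut; the C6–O bond and the C8=C9 unsaturation are traced back to the C6=C7 alkene of 18 through an epoxide (C6–O and C7–O) and a dehydrogenation (C8–H, C9–H). The reason is that 18 carries no oxygen on the seven-membered ring except C10, and its only alkene is at the right place. The gain is that all ring functionality derives from one alkene and one ketone. The demands are epoxidation on the face of H5, enolisation toward C9 (the only possible direction, C1 being quaternary), reductive cleavage of C7–O and not C6–O, and movement of the alkene into conjugation.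

**18 ⇒ 16 (through 17).** The C1–C5 and C8–C9 bonds are cut. This opens both rings at once and replaces three stereocentres by an acyclic chain with one stereocentre and a diene of defined geometry. The forward step must give the trans fusion, relay the C4 configuration to C5 and C1, and outrun solvent capture of the cation.

**16 ⇒ 15 ⇒ 13 + 14 ⇒ 12.** The C9–C10 bond and the C1–Cl bond are cut. Chlorination is moved to the aldehyde stage because there C1 is the only α-carbon, so the halogen goes in regiospecifically and without acid; chlorinating the methyl ketone itself would need acid or an unselective enolisation next to a diene and an ionisable C4–O bond. The gain is a simple α-branched aldehyde. The demands are a mild chlorination, a Grignard addition that does not close the chlorohydrin to an epoxide, and a neutral oxidation.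

**12 ⇒ 11 ⇒ 10 ⇒ 9.** Only functional groups change: the aldehyde is traced to a primary alcohol masked as a pivalate, and the C4 silyl ether to the free carbinol. The pivalate is chosen because it survives the organozinc step and is removed by hydride, not by acid. The demand is that C4–OH is silylated before the aldehyde is freed, or a lactol would form.

**9 ⇒ 4 + 8; 8 ⇒ 7 ⇒ 6 ⇒ 5.** The C3–C4 bond is cut. It is the one bond to C4 that can be formed by catalyst-controlled addition of a primary alkyl nucleophile to an alkenyl ketone, and the cut divides the chain into two pieces of similar size. The forward step needs a salt-free dialkylzinc and discrimination between the dienyl and the isopropyl group of 4.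

**4 ⇒ 3 ⇒ 1 + 2.** The bond between the carbonyl carbon (C4) and the isopropyl carbon is cut, which leads back to a commercial dienal that already holds the (E,E)-diene and the C8 methyl. The forward steps need 1,2-addition and an oxidation that leaves the diene geometry alone.

## Other disconnections considered

**Alternative 1:** The cut is C4–C5. A chiral N-heterocyclic carbene would turn the aldehyde of the achiral triketone 3-(1-methyl-2,7-dioxocycloheptyl)propanal A1 into an acyl-anion equivalent that adds to one of the two enantiotopic ring carbonyls and gives the bicyclic ketol A2.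
- **In favour:** the substrate is achiral and quickly made, the step is catalytic, and it sets the quaternary C1 and the absolute configuration in the ring-forming event. On the source of chirality it is the better plan, since the chosen route needs a separate asymmetric addition and then relay from C4.
- **Against:** A2 is cis-fused and carries a hydroxyl on C5 where the target has a hydrogen anti to the C1 methyl, so the angular oxygen would have to be removed with inversion of the fusion. C4 arrives as a ketone that still needs the isopropyl group. The seven-membered ring arrives as four bare methylenes, so the C8 methyl, the C8=C9 alkene and above all the C6 oxygen would have to be placed on unactivated carbons.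
- **Comparison:** structurally the (4+3) product 18 already holds all fifteen carbons and an alkene at C6=C7. Mechanistically the benzoin is reversible and best established for five- and six-membered diones. In step count it is shorter before the key step and clearly longer after it.

**Alternative 2:** The cuts are C1–C10 and C5–C6. Copper-catalysed conjugate addition of the vinylaluminium reagent A4 to 3-methylcyclopent-2-en-1-one A3 would create the quaternary C1, and the enolate would be trapped at C5 by the aldehyde A5 to give the aldol A6.
- **In favour:** it is convergent, and anti trapping gives the trans relation of the C10 and C6 arms, which equals the chosen plan on the ring-fusion question. The C6 oxygen and the C8 carbonyl arrive at the right oxidation level, and the C8=C9 enone would come from a later aldol condensation without any redox steps; on redox economy it is better than the chosen plan.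
- **Against:** an enolate next to a newly formed quaternary centre is a sluggish aldol donor, and A5 is enolisable. The C6 configuration would rest on an uncertain aldol selectivity. The vinylsilane must be converted into the methyl ketone. The seven-membered aldol closure must be run with three carbonyl groups (C4, C8, C10) and a β-oxygen at C6 that can eliminate. The isopropyl group must then be added to the C4 ketone, whose α-carbon C5 is epimerisable and open to retro-aldol cleavage.
- **Comparison:** it builds the cyclopentane first and closes the large ring by condensation, where the chosen plan closes both rings in one pericyclic or cationic event from a stable acyclic precursor. The step count would be similar, with more selectivity questions spread over more steps.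

**Alternative 3:** The cuts are C6–C7 and C9–C10. The two ends of the linchpin A8 (allylic iodide, then allylsilane) would allylate in turn the C6 and C10 aldehydes of the trans-dialdehyde A7 and give the diol A9 with an exocyclic methylene at C8.
- **In favour:** one reagent brings C7, C8, C9 and the C8 methyl carbon, both oxygens arrive in the annulation, and only oxidation at C10, alkene isomerisation and acylation would remain. After the ring-forming step it is shorter than the chosen plan.
- **Against:** A7 already contains C1, C4 and C5, so the stereochemical problem is moved into a multi-step synthesis of a trans-cyclopentane dialdehyde. Its C5 aldehyde has a β-silyloxy group (elimination) and an epimerisable α-carbon. The two aldehydes must be allylated in a fixed order, the second closure onto the neopentyl C10 aldehyde needs a Lewis acid next to a tertiary silyl ether, the C6 carbinol configuration depends on 1,2-induction, and the two secondary hydroxyls must then be told apart.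
- **Comparison:** the ring is closed by two polar additions and not by a cycloaddition. It is convergent and better in the end game, but weaker in how the C1/C4/C5 triad is made, which the chosen plan sets in the ring-forming step itself.

Key step: step 11

Remark on the chemistry: the antipode of the chiral ligand in step 4 is taken to be the one that delivers the alkyl group to the Si face of the carbonyl of 4 (to be confirmed on a test scale), and compounds 6 to 16 are carried as mixtures of epimers at the methyl-bearing carbon that becomes C1, which is of no consequence because that centre is planar in 17.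

## Route

Step 1
Reactants: 1 (2E,4E)-hexa-2,4-dienal; 2 isopropylmagnesium chloride (2 M in THF)
Product: 3 (4E,6E)-2-methylocta-4,6-dien-3-ol (racemic)
Conditions: iPrMgCl, THF, −78 °C to 0 °C; aq. NH4Cl
Reagents that add atoms: isopropylmagnesium chloride (compound 2), CC(C)[Mg]Cl
Why: Grignard 1,2-addition to a conjugated aldehyde; at low temperature carbonyl addition should outrun 1,4- and 1,6-addition and the diene geometry is not touched. The new carbinol centre is racemic and is removed in step 2.

Step 2
Reactants: 3 (4E,6E)-2-methylocta-4,6-dien-3-ol
Product: 4 (4E,6E)-2-methylocta-4,6-dien-3-one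
Conditions: activated MnO2 (excess), CH2Cl2, rt
Reagents that add atoms: none
Why: Selective oxidation of an allylic (dienylic) alcohol by MnO2 under neutral conditions, which should leave the (E,E)-diene unchanged.

Step 3
Reactants: 5 2-methylbut-3-en-1-ol (racemic)
Product: 6 2-methylbut-3-en-1-yl 2,2-dimethylpropanoate (racemic)
Conditions: tBuCOCl, pyridine, CH2Cl2, 0 °C to rt
Reagents that add atoms: pivaloyl chloride, CC(C)(C)C(Cl)=O
Why: Acylation of a primary alcohol; the pivalate tolerates organoboron and organozinc reagents and is later removed by hydride, not by acid.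

Step 4
Reactants: 6 2-methylbut-3-en-1-yl 2,2-dimethylpropanoate; 4 (4E,6E)-2-methylocta-4,6-dien-3-one
Product: 9 (5R,6E,8E)-5-hydroxy-2-methyl-5-(propan-2-yl)deca-6,8-dien-1-yl 2,2-dimethylpropanoate (both C2 epimers), via alkyldiethylborane 7 (not isolated), via dialkylzinc 8 (not isolated)
Conditions: 6, Et2BH (from BH3·SMe2 + BEt3), 0 °C to rt; ZnEt2, 0 °C, then volatiles removed in vacuo; 4, Ti(OiPr)4 (1.2 equiv), bis(hydroxycamphorsulfonamide) ligand of trans-cyclohexane-1,2-diamine (10 mol %), toluene, rt; aq. NH4Cl
Reagents that add atoms: none
Why: Anti-Markovnikov hydroboration and boron–zinc exchange give a salt-free functionalised dialkylzinc, which adds 1,2 to the ketone in the Ti(OiPr)4-promoted catalytic asymmetric alkylation of ketones, a reaction type for which conjugated ketones are established substrates. The titanium-bound chiral bis(sulfonamide) diol should tell the flat dienyl group from the branched isopropyl group and deliver the primary alkyl group to the Si face of the carbonyl (O > dienyl > isopropyl), which sets C4 as R.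

Step 5
Reactants: 9 (5R,6E,8E)-5-hydroxy-2-methyl-5-(propan-2-yl)deca-6,8-dien-1-yl 2,2-dimethylpropanoate
Product: 10 (5R,6E,8E)-2-methyl-5-(propan-2-yl)-5-(triethylsilyloxy)deca-6,8-dien-1-yl 2,2-dimethylpropanoate
Conditions: Et3SiOTf, 2,6-lutidine, CH2Cl2, −78 °C to 0 °C
Reagents that add atoms: triethylsilyl trifluoromethanesulfonate, CC[Si](CC)(CC)OS(=O)(=O)C(F)(F)F
Why: Silylation of a hindered tertiary alcohol with a silyl triflate and a hindered base at low temperature, conditions under which the doubly allylic C–O bond should not ionise. The triethylsilyl ether is robust enough for the amine/fluoro-alcohol medium of step 11 and is still removable from a tertiary centre at the end.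

Step 6
Reactants: 10 (5R,6E,8E)-2-methyl-5-(propan-2-yl)-5-(triethylsilyloxy)deca-6,8-dien-1-yl 2,2-dimethylpropanoate
Product: 11 (5R,6E,8E)-2-methyl-5-(propan-2-yl)-5-(triethylsilyloxy)deca-6,8-dien-1-ol
Conditions: iBu2AlH (2.5 equiv), CH2Cl2, −78 °C; aq. Rochelle salt
Reagents that add atoms: none
Why: Reductive cleavage of the pivalate by an aluminium hydride; neither acid nor hydroxide is needed, so the tertiary silyl ether and the diene should survive.

Step 7
Reactants: 11 (5R,6E,8E)-2-methyl-5-(propan-2-yl)-5-(triethylsilyloxy)deca-6,8-dien-1-ol
Product: 12 (5R,6E,8E)-2-methyl-5-(propan-2-yl)-5-(triethylsilyloxy)deca-6,8-dienal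
Conditions: Dess–Martin periodinane, NaHCO3, CH2Cl2, 0 °C to rt
Reagents that add atoms: none
Why: Dess–Martin oxidation of a primary alcohol to the aldehyde under buffered conditions; epimerisation at the α-carbon is of no concern.

Step 8
Reactants: 12 (5R,6E,8E)-2-methyl-5-(propan-2-yl)-5-(triethylsilyloxy)deca-6,8-dienal
Product: 13 (5R,6E,8E)-2-chloro-2-methyl-5-(propan-2-yl)-5-(triethylsilyloxy)deca-6,8-dienal
Conditions: NCS, DL-proline (20 mol %), CH2Cl2, 0 °C to rt
Reagents that add atoms: N-chlorosuccinimide, O=C1CCC(=O)N1Cl
Why: Enamine-catalysed α-chlorination of an aldehyde with N-chlorosuccinimide. The methyl-bearing carbon is the only α-carbon, so chlorine is placed regiospecifically on the future C1 and a second chlorination is impossible; the configuration of this centre does not matter.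

Step 9
Reactants: 13 (5R,6E,8E)-2-chloro-2-methyl-5-(propan-2-yl)-5-(triethylsilyloxy)deca-6,8-dienal; 14 methylmagnesium bromide (3 M in Et2O)
Product: 15 (6R,7E,9E)-3-chloro-3-methyl-6-(propan-2-yl)-6-(triethylsilyloxy)undeca-7,9-dien-2-ol (mixture of C2 and C3 epimers)
Conditions: MeMgBr, Et2O, −78 °C; aq. NH4Cl at −78 °C
Reagents that add atoms: methylmagnesium bromide (compound 14), C[Mg]Br
Why: Grignard addition to a non-enolisable α-chloro aldehyde brings in C9; the cold quench keeps the magnesium alkoxide from displacing the tertiary chloride to an epoxide. Both new centres are removed later.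

Step 10
Reactants: 15 (6R,7E,9E)-3-chloro-3-methyl-6-(propan-2-yl)-6-(triethylsilyloxy)undeca-7,9-dien-2-ol
Product: 16 (6R,7E,9E)-3-chloro-3-methyl-6-(propan-2-yl)-6-(triethylsilyloxy)undeca-7,9-dien-2-one (both C3 epimers)
Conditions: Dess–Martin periodinane, NaHCO3, CH2Cl2, rt
Reagents that add atoms: none
Why: Dess–Martin oxidation of the chlorohydrin to the tertiary α-chloro ketone under buffered, non-acidic conditions, which should leave the diene and the tertiary silyl ether untouched.

Step 11
Reactants: 16 (6R,7E,9E)-3-chloro-3-methyl-6-(propan-2-yl)-6-(triethylsilyloxy)undeca-7,9-dien-2-one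
Product: 18 (1S,4R,5R,8R)-4-(triethylsilyloxy)dauc-6-en-10-one, via oxyallyl cation 17 (not isolated)
Conditions: NEt3 (3 equiv), CF3CH2OH, 0.01 M, 0 °C to rt
Reagents that add atoms: none
Why: The amine enolises 16 toward the only enolisable position, the C9 methyl, and the tertiary chloride ionises in the polar, weakly nucleophilic fluoro-alcohol to give the oxyallyl cation 17, whose termini C1 and C9 bond to the termini C5 and C8 of the s-cis diene in a concerted or stepwise (4+3) process. The closest known reaction type is the intramolecular (4+3) cycloaddition of oxyallyl cations generated from α-chloro ketones with tethered butadienes under amine/fluoro-alcohol conditions. The cyclopentane closes by C1–C5 bond formation, a 5-exo-trig closure with respect to the C5=C6 alkene that the three-atom tether C2–C3–C4 enforces; the cycloheptenone is the (4+3) ring itself and is completed when C9 joins C8, formally a 7-endo capture of the C6–C8 allyl cation by the enolate terminus. C1 should be set by an extended (exo-like) arrangement in which the tether sits syn to the oxyallyl oxygen and points away from the diene, which puts the C1 methyl anti to H5 and gives the trans fusion. C5 should be set by the C4 stereocentre: in the nascent five-membered ring the diene arm on C5 lies trans to the bulkier isopropyl group and cis to the silyloxy group, so C1 attacks the diene face that leaves H5 syn to the isopropyl group. C8 follows from suprafacial use of the (E,E)-diene, its methyl ending cis to the C4-bearing arm on the seven-membered ring, and this centre is erased in step 13. The step needs (4+3) closure to outrun solvent capture, Favorskii rearrangement and proton loss (helped by high dilution, the short tether and the non-nucleophilic solvent), trans over cis fusion and the C4-relayed face selectivity (secured only by the conformational preferences above), and survival of the tertiary dienylic silyl ether (the excess amine keeps the medium free of acid).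

Step 12
Reactants: 18 (1S,4R,5R,8R)-4-(triethylsilyloxy)dauc-6-en-10-one
Product: 19 (1S,4R,5S,6R,7S,8R)-6,7-epoxy-4-(triethylsilyloxy)daucan-10-one
Conditions: dimethyldioxirane, acetone, 0 °C
Reagents that add atoms: dimethyldioxirane, CC1(C)OO1
Why: Electrophilic epoxidation of the only alkene by a neutral oxidant that does not bring about Baeyer–Villiger oxidation of the ketone. The oxidant should approach the face that carries H5 and H8, because the other face is blocked by the C8 methyl and by the silyloxy group on C4; this sets C6 (and C7).

Step 13
Reactants: 19 (1S,4R,5S,6R,7S,8R)-6,7-epoxy-4-(triethylsilyloxy)daucan-10-one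
Product: 21 (1S,4R,5S,6R,7S)-6,7-epoxy-4-(triethylsilyloxy)dauc-8-en-10-one, via trimethylsilyl enol ether 20 (not isolated)
Conditions: LiN(SiMe3)2, Me3SiCl, THF, −78 °C; concentrate; Pd(OAc)2 (1.1 equiv), MeCN, rt
Reagents that add atoms: none
Why: Saegusa–Ito dehydrogenation. Only C9 carries α-hydrogens (C1 is quaternary), so enolisation is regiospecific, and silylation in situ at −78 °C keeps the enolate from attacking the epoxide. The palladium enolate loses H8 by syn β-hydride elimination to give the C8=C9 enone, which erases the C8 stereocentre.

Step 14
Reactants: 21 (1S,4R,5S,6R,7S)-6,7-epoxy-4-(triethylsilyloxy)dauc-8-en-10-one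
Product: 22 (1S,4R,5S,6S)-6-hydroxy-4-(triethylsilyloxy)dauc-7-en-10-one
Conditions: SmI2 (2.2 equiv), THF–MeOH, −78 °C
Reagents that add atoms: none
Why: Two single-electron transfers from SmI2 to the γ,δ-epoxy enone cleave the allylic C7–O bond and give a dienolate that methanol protonates at C9, a known reductive opening of vinylogous epoxy ketones. The C6–O bond is not broken, so C6 keeps the configuration set in step 12.

Step 15
Reactants: 22 (1S,4R,5S,6S)-6-hydroxy-4-(triethylsilyloxy)dauc-7-en-10-one
Product: 23 (1S,4R,5S,6S)-6-hydroxy-4-(triethylsilyloxy)dauc-8-en-10-one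
Conditions: DBU (0.5 equiv), CH2Cl2, rt
Reagents that add atoms: none
Why: Base-mediated isomerisation of the β,γ-unsaturated ketone through its dienolate to the conjugated trisubstituted enone. The free hydroxyl is a poor leaving group, so vinylogous elimination should not compete at room temperature.

Step 16
Reactants: 23 (1S,4R,5S,6S)-6-hydroxy-4-(triethylsilyloxy)dauc-8-en-10-one; 24 4-methoxybenzoyl chloride
Product: 25 (1S,4R,5S,6S)-10-oxo-4-(triethylsilyloxy)dauc-8-en-6-yl 4-methoxybenzoate
Conditions: 4-MeOC6H4COCl, pyridine, 4-(dimethylamino)pyridine (cat.), CH2Cl2, 0 °C to rt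
Reagents that add atoms: 4-methoxybenzoyl chloride (compound 24), COc1ccc(C(Cl)=O)cc1
Why: Acylation of the only free hydroxyl by nucleophilic catalysis. A weak base and low temperature are chosen because the new δ-acyloxy enone can eliminate under stronger base.

Step 17
Reactants: 25 (1S,4R,5S,6S)-10-oxo-4-(triethylsilyloxy)dauc-8-en-6-yl 4-methoxybenzoate
Product: 26 (1S,4R,5S,6S)-4-hydroxy-10-oxodauc-8-en-6-yl 4-methoxybenzoate (the target)
Conditions: HF·pyridine, pyridine, THF, 0 °C to rt
Reagents that add atoms: none
Why: Fluoride cleavage of the tertiary silyl ether under weakly acidic, non-basic conditions, which should spare the ester and the enone. C4 is no longer allylic at this stage, so ionisation is not a concern.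

## Compound list

1 | (2E,4E)-hexa-2,4-dienal | C/C=C/C=C/C=O | starting material
2 | isopropylmagnesium chloride | CC(C)[Mg]Cl | starting material
3 | (4E,6E)-2-methylocta-4,6-dien-3-ol (racemic) | C/C=C/C=C/C(O)C(C)C | intermediate
4 | (4E,6E)-2-methylocta-4,6-dien-3-one | C/C=C/C=C/C(=O)C(C)C | intermediate
5 | 2-methylbut-3-en-1-ol (racemic) | C=CC(C)CO | starting material
6 | 2-methylbut-3-en-1-yl 2,2-dimethylpropanoate (racemic) | C=CC(C)COC(=O)C(C)(C)C | intermediate
7 | diethyl[3-methyl-4-(2,2-dimethylpropanoyloxy)butyl]borane (not isolated) | CCB(CC)CCC(C)COC(=O)C(C)(C)C | intermediate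
8 | bis[3-methyl-4-(2,2-dimethylpropanoyloxy)butyl]zinc (not isolated) | CC(CC[Zn]CCC(C)COC(=O)C(C)(C)C)COC(=O)C(C)(C)C | intermediate
9 | (5R,6E,8E)-5-hydroxy-2-methyl-5-(propan-2-yl)deca-6,8-dien-1-yl 2,2-dimethylpropanoate (both C2 epimers) | CC(COC(=O)C(C)(C)C)CC[C@@](O)(C(C)C)/C=C/C=C/C | intermediate
10 | (5R,6E,8E)-2-methyl-5-(propan-2-yl)-5-(triethylsilyloxy)deca-6,8-dien-1-yl 2,2-dimethylpropanoate | CC(COC(=O)C(C)(C)C)CC[C@@](O[Si](CC)(CC)CC)(C(C)C)/C=C/C=C/C | intermediate
11 | (5R,6E,8E)-2-methyl-5-(propan-2-yl)-5-(triethylsilyloxy)deca-6,8-dien-1-ol | CC(CO)CC[C@@](O[Si](CC)(CC)CC)(C(C)C)/C=C/C=C/C | intermediate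
12 | (5R,6E,8E)-2-methyl-5-(propan-2-yl)-5-(triethylsilyloxy)deca-6,8-dienal | CC(C=O)CC[C@@](O[Si](CC)(CC)CC)(C(C)C)/C=C/C=C/C | intermediate
13 | (5R,6E,8E)-2-chloro-2-methyl-5-(propan-2-yl)-5-(triethylsilyloxy)deca-6,8-dienal | CC(Cl)(C=O)CC[C@@](O[Si](CC)(CC)CC)(C(C)C)/C=C/C=C/C | intermediate
14 | methylmagnesium bromide | C[Mg]Br | starting material
15 | (6R,7E,9E)-3-chloro-3-methyl-6-(propan-2-yl)-6-(triethylsilyloxy)undeca-7,9-dien-2-ol (C2 and C3 epimers) | CC(O)C(C)(Cl)CC[C@@](O[Si](CC)(CC)CC)(C(C)C)/C=C/C=C/C | intermediate
16 | (6R,7E,9E)-3-chloro-3-methyl-6-(propan-2-yl)-6-(triethylsilyloxy)undeca-7,9-dien-2-one (both C3 epimers) | CC(=O)C(C)(Cl)CC[C@@](O[Si](CC)(CC)CC)(C(C)C)/C=C/C=C/C | intermediate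
17 | oxyallyl cation (zwitterion) from 16: (6R,7E,9E)-3-methyl-2-oxido-6-(propan-2-yl)-6-(triethylsilyloxy)undeca-1,7,9-trien-3-ylium (not isolated) | C=C([O-])[C+](C)CC[C@@](O[Si](CC)(CC)CC)(C(C)C)/C=C/C=C/C | intermediate
18 | (1S,4R,5R,8R)-4-(triethylsilyloxy)dauc-6-en-10-one (trans-fused; C1 methyl anti to H5; silyloxy syn to the C1 methyl; H8 syn to H5) | C1=C[C@H](C)CC(=O)[C@@]2(C)CC[C@@](O[Si](CC)(CC)CC)(C(C)C)[C@H]12 | intermediate
19 | (1S,4R,5S,6R,7S,8R)-6,7-epoxy-4-(triethylsilyloxy)daucan-10-one (epoxide oxygen syn to H5) | O1[C@H]2[C@@H]1[C@H](C)CC(=O)[C@@]3(C)CC[C@@](O[Si](CC)(CC)CC)(C(C)C)[C@H]23 | intermediate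
20 | (1S,4R,5S,6R,7S,8R)-6,7-epoxy-4-(triethylsilyloxy)-10-(trimethylsilyloxy)dauc-9-ene (not isolated) | O1[C@H]2[C@@H]1[C@H](C)C=C(O[Si](C)(C)C)[C@@]3(C)CC[C@@](O[Si](CC)(CC)CC)(C(C)C)[C@H]23 | intermediate
21 | (1S,4R,5S,6R,7S)-6,7-epoxy-4-(triethylsilyloxy)dauc-8-en-10-one | O1[C@H]2[C@@H]1C(C)=CC(=O)[C@@]3(C)CC[C@@](O[Si](CC)(CC)CC)(C(C)C)[C@H]23 | intermediate
22 | (1S,4R,5S,6S)-6-hydroxy-4-(triethylsilyloxy)dauc-7-en-10-one | O[C@H]1C=C(C)CC(=O)[C@@]2(C)CC[C@@](O[Si](CC)(CC)CC)(C(C)C)[C@H]12 | intermediate
23 | (1S,4R,5S,6S)-6-hydroxy-4-(triethylsilyloxy)dauc-8-en-10-one | O[C@H]1CC(C)=CC(=O)[C@@]2(C)CC[C@@](O[Si](CC)(CC)CC)(C(C)C)[C@H]12 | intermediate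
24 | 4-methoxybenzoyl chloride | COc1ccc(C(Cl)=O)cc1 | starting material
25 | (1S,4R,5S,6S)-10-oxo-4-(triethylsilyloxy)dauc-8-en-6-yl 4-methoxybenzoate | COc1ccc(C(=O)O[C@H]2CC(C)=CC(=O)[C@@]3(C)CC[C@@](O[Si](CC)(CC)CC)(C(C)C)[C@H]23)cc1 | intermediate
26 | (1S,4R,5S,6S)-4-hydroxy-10-oxodauc-8-en-6-yl 4-methoxybenzoate, that is (3R,3aS,4S,8aS)-3-hydroxy-6,8a-dimethyl-8-oxo-3-(propan-2-yl)-1,2,3,3a,4,5,8,8a-octahydroazulen-4-yl 4-methoxybenzoate | COc1ccc(C(=O)O[C@H]2CC(C)=CC(=O)[C@@]3(C)CC[C@@](O)(C(C)C)[C@H]23)cc1 | target

## Step count and risks

Total step count: 17. Longest linear sequence: 16 steps (from 1 to 26 through steps 1, 2 and 4 to 17); step 3 is a one-step side branch.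

**Step 11 (key step).** The most likely failure is loss of the cation to solvent capture or to the Favorskii pathway before the unactivated, acyclic diene reacts. Competing cis fusion, attack on the diene face syn to the isopropyl group, and solvolytic ionisation at the tertiary, doubly allylic C4–O bond in the ionising solvent are further risks.

The fallback sets out from 16 and returns at 18. LiN(SiMe3)2 and Me3SiCl (THF, −78 °C; only the C9 methyl can be deprotonated) would give the 2-silyloxyallylic chloride (6R,7E,9E)-3-chloro-3-methyl-6-(propan-2-yl)-6-(triethylsilyloxy)-2-(trimethylsilyloxy)undeca-1,7,9-triene F1. Ionisation of F1 with AgO2CCF3 in CH2Cl2 at −78 °C would give the more electrophilic 2-silyloxyallyl cation in an aprotic medium without nucleophilic solvent. Loss of the trimethylsilyl group from the cycloadduct gives 18. This is the known silver-salt variant of the (4+3) cycloaddition of 2-silyloxyallyl halides.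

**Step 4.** The catalyst may discriminate poorly between the isopropyl and the dienyl group, and addition to a hindered conjugated ketone may be slow enough for conjugate addition or enolisation to compete.

The fallback sets out from 4 and 6 and returns at 9. It replaces catalyst control by stereospecific transfer.
- Corey–Bakshi–Shibata reduction of 4 (BH3·SMe2 with the antipode of the B-methyl oxazaborolidine from diphenylprolinol that gives the R alcohol) would give (3R,4E,6E)-2-methylocta-4,6-dien-3-ol F2.
- iPr2NCOCl and NEt3 would convert F2 into (3R,4E,6E)-2-methylocta-4,6-dien-3-yl N,N-di(propan-2-yl)carbamate F3.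
- Hydroboration of 6 with pinacolborane and RhCl(PPh3)3 would give 2-methyl-4-(4,4,5,5-tetramethyl-1,3,2-dioxaborolan-2-yl)butyl 2,2-dimethylpropanoate F4.
- Lithiation of F3 (s-BuLi, Et2O, −78 °C), borylation with F4 and 1,2-migration on warming with MgBr2·OEt2 would give (5S,6E,8E)-2-methyl-5-(propan-2-yl)-5-(4,4,5,5-tetramethyl-1,3,2-dioxaborolan-2-yl)deca-6,8-dien-1-yl 2,2-dimethylpropanoate F5. The migration proceeds with inversion at carbon.
- Oxidation of F5 (NaOH, H2O2, 0 °C) with retention would give 9.

**Step 13.** The enolate may open the neighbouring epoxide to a cyclopropane before it is silylated. The zerovalent palladium formed in the oxidation may also open the new vinyl epoxide.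

The fallback sets out from 18 and returns at 21, with the order of the two operations reversed. LiN(SiMe3)2 and Me3SiCl would give (1S,4R,5R,8S)-4-(triethylsilyloxy)-10-(trimethylsilyloxy)dauca-6,9-diene F6. Pd(OAc)2 in MeCN would then give (1S,4R,5R)-4-(triethylsilyloxy)dauca-6,8-dien-10-one F7. Dimethyldioxirane should epoxidise the more electron-rich distal C6=C7 alkene of F7 on the face of H5 and give 21. No enolate is then formed in the presence of an epoxide, and the epoxide never meets palladium.

**Step 15.** Conjugation may stay incomplete, because in a seven-membered ring the conjugated and the β,γ-unsaturated ketone can lie close in energy. Forcing the equilibrium with more base or heat invites vinylogous loss of water.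

The fallback sets out from 21 and returns at 23, and makes no new compound. Palladium-catalysed formate hydrogenolysis of the vinyl epoxide (Pd2(dba)3·CHCl3, PBu3, HCO2H, NEt3, THF) delivers hydride to C7 of the π-allyl palladium intermediate, the known course for γ,δ-epoxy-α,β-unsaturated carbonyl compounds. This gives the conjugated enone directly and replaces steps 14 and 15.

## Further compounds

F1 | step 11 | (6R,7E,9E)-3-chloro-3-methyl-6-(propan-2-yl)-6-(triethylsilyloxy)-2-(trimethylsilyloxy)undeca-1,7,9-triene (both C3 epimers) | C=C(O[Si](C)(C)C)C(C)(Cl)CC[C@@](O[Si](CC)(CC)CC)(C(C)C)/C=C/C=C/C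
F2 | step 4 | (3R,4E,6E)-2-methylocta-4,6-dien-3-ol | C/C=C/C=C/[C@H](O)C(C)C
F3 | step 4 | (3R,4E,6E)-2-methylocta-4,6-dien-3-yl N,N-di(propan-2-yl)carbamate | C/C=C/C=C/[C@H](OC(=O)N(C(C)C)C(C)C)C(C)C
F4 | step 4 | 2-methyl-4-(4,4,5,5-tetramethyl-1,3,2-dioxaborolan-2-yl)butyl 2,2-dimethylpropanoate | CC(CCB1OC(C)(C)C(C)(C)O1)COC(=O)C(C)(C)C
F5 | step 4 | (5S,6E,8E)-2-methyl-5-(propan-2-yl)-5-(4,4,5,5-tetramethyl-1,3,2-dioxaborolan-2-yl)deca-6,8-dien-1-yl 2,2-dimethylpropanoate | CC(COC(=O)C(C)(C)C)CC[C@@](B1OC(C)(C)C(C)(C)O1)(C(C)C)/C=C/C=C/C
F6 | step 13 | (1S,4R,5R,8S)-4-(triethylsilyloxy)-10-(trimethylsilyloxy)dauca-6,9-diene | C1=C[C@H](C)C=C(O[Si](C)(C)C)[C@@]2(C)CC[C@@](O[Si](CC)(CC)CC)(C(C)C)[C@H]12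
F7 | step 13 | (1S,4R,5R)-4-(triethylsilyloxy)dauca-6,8-dien-10-one | C1=CC(C)=CC(=O)[C@@]2(C)CC[C@@](O[Si](CC)(CC)CC)(C(C)C)[C@H]12
F0 | step 15 | none | none
A1 | alternative 1 | 3-(1-methyl-2,7-dioxocycloheptyl)propanal | CC1(CCC=O)C(=O)CCCCC1=O
A2 | alternative 1 | cis-fused 7-hydroxy-1-methylbicyclo[5.3.0]decane-2,8-dione (hydroxyl on C5, ketones at C4 and C10 in the numbering used here) | C1CCCC(=O)[C@@]2(C)CCC(=O)[C@@]12O
A3 | alternative 2 | 3-methylcyclopent-2-en-1-one | CC1=CC(=O)CC1
A4 | alternative 2 | bis(2-methylpropyl)[1-(trimethylsilyl)ethenyl]aluminium | C=C([Si](C)(C)C)[Al](CC(C)C)CC(C)C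
A5 | alternative 2 | (2-methyl-1,3-dioxolan-2-yl)acetaldehyde | CC1(CC=O)OCCO1
A6 | alternative 2 | 2-[1-hydroxy-2-(2-methyl-1,3-dioxolan-2-yl)ethyl]-3-methyl-3-[1-(trimethylsilyl)ethenyl]cyclopentan-1-one (C1, C5 and C6 configured as in the target) | O[C@@H](CC1(C)OCCO1)[C@@H]2[C@@](C)(C(=C)[Si](C)(C)C)CCC2=O
A7 | alternative 3 | trans-1-methyl-3-(propan-2-yl)-3-(triethylsilyloxy)cyclopentane-1,2-dicarbaldehyde (C1, C4 and C5 configured as in 18) | O=C[C@@]1(C)CC[C@@](O[Si](CC)(CC)CC)(C(C)C)[C@@H]1C=O
A8 | alternative 3 | 3-iodo-2-[(trimethylsilyl)methyl]prop-1-ene | C=C(CI)C[Si](C)(C)C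
A9 | alternative 3 | 1-methyl-8-methylidene-4-(propan-2-yl)-4-(triethylsilyloxy)bicyclo[5.3.0]decane-6,10-diol in the numbering used here (C1, C4, C5 and C6 configured as in the target) | O[C@H]1CC(=C)C[C@H](O)[C@@]2(C)CC[C@@](O[Si](CC)(CC)CC)(C(C)C)[C@H]12
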